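Labels: quinolone A and pyran A hold C-a (the CH that bears the isobutenyl group). Quinolone B and pyran B hold C-d (CMe2). The two pyrans share the cis ring-fusion bond C-b–C-c (C-b = CH on C-3 of quinolone B, C-c = O–CH).
Cuts: one retrosynthetic move breaks the aryl ether bond C-4(B)–O(C-d), the fusion bond C-b–C-c and the bond C-a–C-3(A). The two halves, epoxy ether 10 and chlorodiene 7, are then cut at the oxirane oxygen, the enol ether C–O bond, the C-b=C-a double bond and the formyl/chloro groups. Both halves fall back on quinolone 1.
Enabling feature: in pyran A the atoms C-3(A)=C-4(A)–O–C-c form a 2-oxadiene as soon as C-c is electron-deficient. C-c stands next to the oxygen-bearing C-d, so C-c, C-d and that oxygen are a masked 2-aryloxy-3,3-dimethyloxirane. C-4 of quinolone B is a vinylogous acyl carbon that can carry chloride.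
Forward: 1 gives 7 (chloroformylation, Wittig) and 10 (O-alkenylation, epoxidation). In one flask the diene opens the strained oxirane, pyran A closes by a polar [4+2], and the released oxygen closes pyran B at C-4(B).
Stereochemistry: C-c comes from a Shi epoxidation and is passed on with inversion. C-b and C-a follow from the endo, suprafacial addition to the E double bond.

Key step: step 5

Assumption: in the spiro transition state of the ketone-catalysed epoxidation the aryloxy group of 9 is taken to occupy the place of the alkyl group of a 2-methylalk-2-ene, so the L-fructose-derived ketone should give (S)-10; if the sense is opposite, the D-fructose-derived ketone is used.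

Step 1
Reactants: 1 4-hydroxy-1-methylquinolin-2(1H)-one
Product: 3 4-chloro-1-methyl-2-oxo-1,2-dihydroquinoline-3-carbaldehyde, via iminium chloride 2 (not isolated)
Conditions: POCl3 (4 equiv), DMF, 0 to 70 °C; then ice-water
Reagents that add atoms: N,N-dimethylformamide CN(C)C=O; phosphoryl chloride O=P(Cl)(Cl)Cl; water O
Why: Vilsmeier–Haack chloroformylation, well established for 4-hydroxycoumarins and 4-hydroxy-2-quinolones: the chloroiminium salt attacks the nucleophilic C-3 of the vinylogous acid, the activated 4-oxygen is replaced by chloride, and water hydrolyses iminium salt 2 to the aldehyde; no stereocentre is formed.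

Step 2
Reactants: 3 4-chloro-1-methyl-2-oxo-1,2-dihydroquinoline-3-carbaldehyde; 4 (3-methylbut-2-en-1-yl)triphenylphosphonium bromide
Product: 7 4-chloro-1-methyl-3-[(1E)-4-methylpenta-1,3-dien-1-yl]quinolin-2(1H)-one, via prenylidene ylide 5 (not isolated), via 1Z-diene 6 (not isolated)
Conditions: 4, NaN(SiMe3)2, THF, 0 °C; ylide solution added to 3, THF, −78 °C to rt; then I2 (5 mol %), daylight, rt
Reagents that add atoms: none
Why: Wittig olefination: at −78 °C the semi-stabilised allylic ylide 5 should add to the non-enolisable, very electrophilic aldehyde faster than to C-4, and iodine-atom catalysis equilibrates the 1Z isomer 6 to the less crowded 1E-diene 7, whose geometry later fixes the trans relation at C-a/C-b.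

Step 3
Reactants: 1 4-hydroxy-1-methylquinolin-2(1H)-one; 8 (2-methylprop-1-en-1-yl)boronic acid
Product: 9 1-methyl-4-[(2-methylprop-1-en-1-yl)oxy]quinolin-2(1H)-one
Conditions: Cu(OAc)2 (20 mol %), pyridine (3 equiv), 4 Å molecular sieves, O2 (1 atm), CH2Cl2, rt
Reagents that add atoms: none
Why: Chan–Lam–Evans oxidative C–O coupling, known for phenols and carboxylic acids with alkenylboron reagents: the acidic 4-OH binds to copper, the alkenyl group moves from boron to copper, and reductive elimination from trivalent copper gives the enol ether at oxygen rather than at C-3; no stereocentre is formed.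

Step 4
Reactants: 9 1-methyl-4-[(2-methylprop-1-en-1-yl)oxy]quinolin-2(1H)-one
Product: 10 4-{[(2S)-3,3-dimethyloxiran-2-yl]oxy}-1-methylquinolin-2(1H)-one
Conditions: L-fructose-derived Shi ketone (1,2:4,5-di-O-isopropylidene-β-L-erythro-hexo-2,3-diulo-2,6-pyranose, 30 mol %), KHSO5 (as Oxone, 2KHSO5·KHSO4·K2SO4), K2CO3, Bu4NHSO4 (5 mol %), MeCN–CH2(OMe)2 / aq. Na2B4O7 buffer, pH 10.5, −10 to 0 °C; extraction, filtration through Et3N-washed silica
Reagents that add atoms: potassium peroxymonosulfate [K+].[O-]S(=O)(=O)OO
Why: Shi epoxidation, known to give isolable non-racemic epoxides from trisubstituted enol esters and enol ethers: the chiral dioxirane attacks the only electron-rich, non-aromatic double bond through a spiro transition state, the catalyst selects the face and sets the (S) centre at C-c, and the electron-poor vinylogous-carbamate oxygen together with the basic buffer should keep the epoxy ether intact.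

Step 5
Reactants: 10 4-{[(2S)-3,3-dimethyloxiran-2-yl]oxy}-1-methylquinolin-2(1H)-one; 7 4-chloro-1-methyl-3-[(1E)-4-methylpenta-1,3-dien-1-yl]quinolin-2(1H)-one
Product: 12 target dimer (C-a R, C-b S, C-c S; H on C-b and H on C-c cis, isobutenyl group on C-a trans to quinolone B), via seco-chloride TBS ether 11 (not isolated)
Conditions: 7 (1.5 equiv), t-BuMe2SiOTf (1.2 equiv), 2,6-di-tert-butyl-4-methylpyridine (1.5 equiv), CH2Cl2–toluene 1:1, −78 °C, slow addition of 10, then to −40 °C; then Bu4NF (3 equiv, THF), −40 to 40 °C, same flask
Reagents that add atoms: none
Why: Proposed new method: t-BuMe2SiOTf silylates the oxirane oxygen of 10, and the diene terminus of 7 that carries quinolone B attacks the acetal-level carbon C-c from the side opposite to the breaking C–O bond, so that ring strain is released, C-b–C-c is made and a 1,1-dimethylallyl cation is left beside a tertiary silyloxy group; C-3 of quinolone A, an enol-ether carbon, captures the secondary end C-a of this cation, the hindered pyridine takes the proton to give 11, and fluoride then frees the tertiary alkoxide, which displaces chloride from C-4 of quinolone B. The closest known reaction types are the oxa-Povarov synthesis of chromans from aryl alkyl acetals, SnCl4 and alkenes, the invertive Lewis-acid opening of 1,2-anhydro sugars and aryl oxiranes by carbon π-nucleophiles, epoxide-initiated cation–olefin cyclisation, and alkoxide addition–elimination at 4-chloro-2-quinolones; new is the use of an epoxy ether as a chiral oxocarbenium equivalent whose departing oxygen is kept for the second ring. Pyran A closes as a stepwise polar [4+2] (2-oxadiene C-3=C-4–O–C-c plus alkene C-b=C-a, the last bond being a six-membered closure of C-3 onto the allyl cation), and pyran B closes by 6-endo-trig addition followed by loss of chloride. C-c is controlled by the (S)-oxirane through inversion, C-b by the endo position of quinolone B relative to the outward-pointing silyloxy-isopropyl group (the exo alternative would push the isobutenyl group under the lactam ring of quinolone A), and C-a by suprafacial addition to the E-alkene, reinforced by allylic strain with the C-2 carbonyl of quinolone A, which keeps the isobutenyl group pseudo-axial and trans to quinolone B. The step needs attack at C-c and not at the CMe2 carbon (secured by the aryloxy donor and the lower substitution of C-c), attack by the diene terminus C-b and not by the isobutenyl end (only this mode gives a tertiary allyl cation and avoids a quaternary centre), carbon rather than oxygen capture of the cation (bulky silyl cap, reversible allylic C–O bond formation against final C–C closure with proton loss), and bond formation ahead of free ionisation (electron-poor vinylogous-carbamate oxygen, non-polar medium, −78 °C, slow addition of 10 to excess 7).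

Compound list
1 | 4-hydroxy-1-methylquinolin-2(1H)-one | Cn1c(=O)cc(O)c2ccccc21 | starting material
2 | [(4-chloro-1-methyl-2-oxo-1,2-dihydroquinolin-3-yl)methylidene]dimethyliminium chloride | C[N+](C)=Cc1c(Cl)c2ccccc2n(C)c1=O.[Cl-] | intermediate
3 | 4-chloro-1-methyl-2-oxo-1,2-dihydroquinoline-3-carbaldehyde | O=Cc1c(Cl)c2ccccc2n(C)c1=O | intermediate
4 | (3-methylbut-2-en-1-yl)triphenylphosphonium bromide | CC(C)=CC[P+](c1ccccc1)(c1ccccc1)c1ccccc1.[Br-] | starting material
5 | (3-methylbut-2-en-1-ylidene)triphenylphosphorane | CC(C)=CC=P(c1ccccc1)(c1ccccc1)c1ccccc1 | intermediate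
6 | 4-chloro-1-methyl-3-[(1Z)-4-methylpenta-1,3-dien-1-yl]quinolin-2(1H)-one | CC(C)=C/C=C\c1c(Cl)c2ccccc2n(C)c1=O | intermediate
7 | 4-chloro-1-methyl-3-[(1E)-4-methylpenta-1,3-dien-1-yl]quinolin-2(1H)-one | CC(C)=C/C=C/c1c(Cl)c2ccccc2n(C)c1=O | intermediate
8 | (2-methylprop-1-en-1-yl)boronic acid | CC(C)=CB(O)O | starting material
9 | 1-methyl-4-[(2-methylprop-1-en-1-yl)oxy]quinolin-2(1H)-one | CC(C)=COc1cc(=O)n(C)c2ccccc12 | intermediate
10 | 4-{[(2S)-3,3-dimethyloxiran-2-yl]oxy}-1-methylquinolin-2(1H)-one | CC1(C)O[C@H]1Oc1cc(=O)n(C)c2ccccc12 | intermediate
11 | pyran A closed, pyran B open: dihydropyrano[3,2-c]quinolin-5-one with isobutenyl on C-a (R), 4-chloro-1-methyl-2-oxoquinolin-3-yl on C-b (S) and 2-(tert-butyldimethylsilyloxy)propan-2-yl on C-c (S) | CC(C)=C[C@H]1c2c(c3ccccc3n(C)c2=O)O[C@H](C(C)(C)O[Si](C)(C)C(C)(C)C)[C@@H]1c1c(Cl)c3ccccc3n(C)c1=O | intermediate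
12 | target CNP0107253.2, cis-fused bis(pyrano[3,2-c]quinolin-5-one) (C-a R, C-b S, C-c S) | CC(C)=C[C@H]1c2c(c3ccccc3n(C)c2=O)O[C@H]2[C@@H]1c1c(c3ccccc3n(C)c1=O)OC2(C)C | target

Total steps: 5. Longest linear sequence: 3 steps (1 → 9 → 10 → 12, or 1 → 3 → 7 → 12).

Steps most likely to fail

1. Step 5 (new method).
- Free ionisation of the silylated epoxy ether may occur before the diene arrives. That would cause loss of the stereochemical information, a 1,2-methyl shift, or alkylation at C-3 of a second molecule of 10.
- The allyl cation may be captured at oxygen instead of carbon.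
- The endo/exo preference at C-b may be weak.

The fallback uses known chemistry and a different bond set. It sets out from 1 and comes back at 12. Condensation of 1 with 3-methylbut-2-enal (ethylenediammonium diacetate, toluene, reflux; Knoevenagel condensation and oxa-6π electrocyclisation) should give N-methylflindersine F1. Heating F1 (o-dichlorobenzene, sealed tube, about 180 °C) opens part of it to the quinone methide. This adds as a heterodiene to the pyran double bond of a second molecule in an inverse-demand hetero-Diels–Alder reaction, and the ring alkene dictates the cis fusion. After separation from isomeric adducts this should give the racemic dimer F2. Preparative HPLC on a polysaccharide chiral phase then delivers 12.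

2. Step 4.
- The epoxy ether may be opened hydrolytically in the aqueous buffer.
- Facial selectivity may be poor, because the catalyst must tell a hydrogen from an aryloxy group on one olefin carbon.

The fallback replaces asymmetric catalysis by resolution. It sets out from 9 and comes back at 10. Epoxidation of 9 with an acetone-free dimethyldioxirane solution (CH2Cl2, −40 °C, anhydrous and neutral) should give the racemic epoxy ether F3. Its enantiomers are separated by supercritical-fluid chromatography on a chiral phase with an aprotic modifier (CO2/MeCN), and the (S) enantiomer is 10.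

3. Step 3.
- Oxidative coupling at the nucleophilic C-3 of 1 may compete with C–O bond formation.
- Protodeboronation or homocoupling of 8 may outrun the C–O coupling.

The fallback makes the C–O bond at an sp3 carbon and then moves the double bond. It sets out from 1 and comes back at 9. Mitsunobu reaction of 1 with 2-methylprop-2-en-1-ol (PPh3, DIAD, THF, 0 °C to rt), which is O-selective because the lactam nitrogen is blocked, should give the methallyl ether F4. RuHCl(CO)(PPh3)3 (5 mol %, toluene, 80 °C, below the onset of Claisen rearrangement) then migrates the double bond into conjugation with oxygen to give 9.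

Further compounds
F1 | step 5 | N-methylflindersine (2,2,6-trimethyl-2,6-dihydro-5H-pyrano[3,2-c]quinolin-5-one) | CC1(C)C=Cc2c(O1)c1ccccc1n(C)c2=O
F2 | step 5 | racemic dimer (12 and its enantiomer) | CC(C)=C[C@H]1c2c(c3ccccc3n(C)c2=O)O[C@H]2[C@@H]1c1c(c3ccccc3n(C)c1=O)OC2(C)C.CC(C)=C[C@@H]1c2c(c3ccccc3n(C)c2=O)O[C@@H]2[C@H]1c1c(c3ccccc3n(C)c1=O)OC2(C)C
F3 | step 4 | racemic epoxy ether (10 and its enantiomer) | CC1(C)O[C@H]1Oc1cc(=O)n(C)c2ccccc12.CC1(C)O[C@@H]1Oc1cc(=O)n(C)c2ccccc12
F4 | step 3 | 1-methyl-4-[(2-methylprop-2-en-1-yl)oxy]quinolin-2(1H)-one | C=C(C)COc1cc(=O)n(C)c2ccccc12
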